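The data come from a simulation for an exercise, noise included.

Put the coupling partner in at 80 min and leave the starting material out: that is my own reckoning, and here is its ground.

all flasks: starting material 38 mM; coupling partner 34.2 mM

| charge | remark | time |
|---|---|---|
| green | the very flask that is asked about, followed so far |  |
| flask |  | 80 min |

- green (time / min: target / %, starting material / %): 6.00: 7.1, 87.6; 10.0: 11.9, 83.3; 15.0: 13.0, 75.0; 25.0: 17.2, 60.6; 30.0: 17.3, 56.5; 50.0: 20.4, 37.6; 80.0: 15.7, 23.8

(scatter of a reading: 1 percentage point)

- north-west: at 80 min add coupling partner, 50.0 % of the amount charged, then wait 2.5 h
- west: at 80 min add starting material, 50.0 % of the amount charged, then wait 2.5 h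
- south-east: change nothing and wait 2.5 h more

- the volume of additions can be left aside
- a reading or a percentage of target counts all its forms, free or not

* target, in percent of the starting material first charged, at 80 min
* the remedy with the largest gain of target, or "none" below 2 percentage points (north-west / west / south-east / none)
* target present, in percent of the starting material first charged, after north-west
* target present, in percent of the starting material first charged, after south-east

Assume that each starting material consumed does one of two things: with coupling partner it makes a target, or it spends a target already there. Count the made-to-spent ratio r, a selectivity factor, as (starting material consumed + target gained) over (starting material consumed − target gained). Target climbs while r exceeds unity and falls while r is below unity, so the peak is the crossing. For the green run up to 80.0 min, r reads 1.52.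

Now set two stretches of the green run side by side. From 10.0 min to 25.0 min, r reads 1.61. From 50.0 min to 80.0 min, it reads 0.492. The late stretch ends lower because less is made than spent. By the same count, c(coupling partner) has dropped from 27.0 mM at 15.0 min to 16.7 mM at 80.0 min.

Spend the 23.8 % of starting material read at 80.0 min at that late r, and I estimate that waiting leaves about 7.59 %. With r counted from 30.0 min to 80.0 min, which reads 0.907, the estimate is about 14.5 %. At the late r, extra starting material spends more target than it makes. Extra partner lifts c(coupling partner) to 33.8 mM, above the 27.0 mM at 15.0 min. Scale the early r by the target readings at 15.0 min and 80.0 min, which gives 1.33, and expect about 19.1 % after north-west.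

The forecast differs: 16.5 % now, none as best, 2.5 % after north-west, 2 % after south-east. It adds: “The main uncertainty is whether the loss stalls.”

The flask gives 16.4 % now and north-west as best, with 22.1 % after it and 13.3 % after south-east. West changes target by −9.6 percentage points.

    starting material + target → side product (k = 0.0220 M⁻¹ s⁻¹)
    starting material → decomposition product (k = 3.10 × 10⁻⁷ s⁻¹)
    crystals ⇌ target, rate k3*(cs3 - [target]) while solid is left; crystals form when [target] > cs3 (solubility = 13.0 mM, k = 0.120 s⁻¹)
    starting material + coupling partner → target, rate k4*[starting material]*[coupling partner]^1.5 (k = 0.0500 M⁻¹·⁵ s⁻¹)

Run the same count on the neighbour charged with 65 mM of starting material, which has 0.526 equiv of partner. At 80.0 min it holds 33 % of its starting material and 5.73 % target. So r is 1.19, lower than the green run's 1.52. In concentration, that neighbour holds 3.72 mM of target against 6.22 mM in the flask.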